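**Plan**

Numbering: ring C1–C14 = C1H2, C2H=C3(CO2Me), C4H2, C5H2, C6H=C7(Me), C8H2, C9H2, C10H=C11(Me), C12H2, C13H2, C14H (stereocentre). C15 is the exocyclic C(=CH2) and C16–C19 the homoprenyl tail.
Enabling feature: in the 14-membered ring, C14 is allylic to the exocyclic 1,1-disubstituted alkene C15=CH2 (retron of an SN2′ displacement on C14H=C15–CH2Cl). Its neighbour C13 is homoallylic to C10=C11 (retron of a terminal 1,3-diene hydroboration), so cutting C13–C14 gives the achiral open-chain hexaene chloride 20.
Further cuts: C1–C14 (allyl–alkenyl Stille coupling), C3–CO2Me (enol triflate carbonylation), C4–C5 (acetoacetate dianion alkylation), C12=C13 (Wittig), C15–C16 (carbomagnesiation of propargyl alcohol).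
Forward: neryl acetate is oxidised at C12, methylenated, extended by C1–C4 and carbonylated to the west bromide 13. This is joined to the east stannane 18, the alcohol becomes the chloride, and the only ring is closed last by one-pot hydroboration and copper-catalysed enantioselective SN2′ allyl–alkyl coupling.
Stereochemistry: 6Z comes from nerol, 10E from the SeO2 oxidation, 2E from the (E)-enol triflate, and the (Z)-allyl chloride from anti-carbomagnesiation. The single stereocentre C14 (R) comes from the chiral bisphosphine on copper in the ring closure.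

Key step: step 14

Assumption: the sense of induction of the DTBM-SEGPHOS–copper catalyst on a 2-alkyl-substituted (Z)-allyl chloride cannot be predicted with certainty; the ligand enantiomer is chosen to deliver R at C14 once a model coupling shows the sense.

**Route**

Step 1
Reactants: 1 neryl acetate, (2Z)-3,7-dimethylocta-2,6-dien-1-yl acetate
Product: 2 (2Z,6E)-8-hydroxy-3,7-dimethylocta-2,6-dien-1-yl acetate
Conditions: SeO2 (0.1 equiv), t-BuOOH (3 equiv), salicylic acid (0.1 equiv), CH2Cl2, 0 °C to rt
Reagents that add atoms: tert-butyl hydroperoxide, CC(C)(C)OO; selenium dioxide (oxygen relay), O=[Se]=O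
Why: Riley-type allylic oxidation (ene reaction, then [2,3]-shift) attacks the electron-rich alkene remote from the acetate at its (E)-methyl group, which fixes the 10E geometry.

Step 2
Reactants: 2 (2Z,6E)-8-hydroxy-3,7-dimethylocta-2,6-dien-1-yl acetate
Product: 3 (2Z,6E)-3,7-dimethyl-8-oxoocta-2,6-dien-1-yl acetate
Conditions: activated MnO2 (excess), CH2Cl2, rt
Reagents that add atoms: none
Why: MnO2 oxidation is selective for allylic alcohols and gives the enal without touching the acetate or either alkene geometry.

Step 3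
Reactants: 3 (2Z,6E)-3,7-dimethyl-8-oxoocta-2,6-dien-1-yl acetate
Product: 4 (2Z,6E)-3,7-dimethylnona-2,6,8-trien-1-yl acetate
Conditions: MePPh3Br, n-BuLi, THF, 0 °C; then 3, −78 to 0 °C
Reagents that add atoms: methyltriphenylphosphonium bromide, C[P+](c1ccccc1)(c1ccccc1)c1ccccc1.[Br-]
Why: Wittig methylenation of the aldehyde is much faster than attack on the acetate and turns the enal into the terminal 1,3-diene (C12=C13) with the E alkene untouched.

Step 4
Reactants: 4 (2Z,6E)-3,7-dimethylnona-2,6,8-trien-1-yl acetate
Product: 5 (2Z,6E)-3,7-dimethylnona-2,6,8-trien-1-ol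
Conditions: K2CO3 (0.2 equiv), MeOH, rt
Reagents that add atoms: none
Why: Base-catalysed transesterification (Zemplén-type methanolysis) removes the acetate under conditions that leave the triene unchanged.

Step 5
Reactants: 5 (2Z,6E)-3,7-dimethylnona-2,6,8-trien-1-ol
Product: 6 (3E,7Z)-9-bromo-3,7-dimethylnona-1,3,7-triene
Conditions: CBr4, PPh3, CH2Cl2, −30 to 0 °C, used at once
Reagents that add atoms: carbon tetrabromide, BrC(Br)(Br)Br
Why: Appel bromination displaces the oxyphosphonium ion by SN2 under neutral conditions, so the Z allylic geometry and the acid-sensitive diene are kept.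

Step 6
Reactants: 6 (3E,7Z)-9-bromo-3,7-dimethylnona-1,3,7-triene; 7 methyl acetoacetate
Product: 9 methyl (6Z,10E)-7,11-dimethyl-3-oxotrideca-6,10,12-trienoate, via acetoacetate dianion 8 (not isolated)
Conditions: 7, NaH, THF, 0 °C; n-BuLi, 0 °C; then 6, 0 °C to rt; aq. NH4Cl
Reagents that add atoms: none
Why: γ-Alkylation of the acetoacetate dianion takes place at the more basic terminal carbon by SN2 attack on the primary allylic bromide and brings in C1–C4 in one operation.

Step 7
Reactants: 9 methyl (6Z,10E)-7,11-dimethyl-3-oxotrideca-6,10,12-trienoate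
Product: 10 methyl (2E,6Z,10E)-7,11-dimethyl-3-{[(trifluoromethyl)sulfonyl]oxy}trideca-2,6,10,12-tetraenoate
Conditions: Tf2O, aq. Me4NOH (25 %), toluene, 5–10 °C
Reagents that add atoms: triflic anhydride, O=S(=O)(OS(=O)(=O)C(F)(F)F)C(F)(F)F
Why: O-Sulfonylation of the non-chelated tetramethylammonium enolate under biphasic Schotten–Baumann-type conditions gives the (E)-enol triflate (ester and triflate trans), which is the origin of the C2=C3 geometry.

Step 8
Reactants: 10 the (E)-enol triflate ester
Product: 11 (2E,6Z,10E)-1-hydroxy-7,11-dimethyltrideca-2,6,10,12-tetraen-3-yl trifluoromethanesulfonate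
Conditions: i-Bu2AlH (2.3 equiv), CH2Cl2, −78 °C; aq. potassium sodium tartrate
Reagents that add atoms: none
Why: i-Bu2AlH reduces the conjugated ester by 1,2-addition to the allylic alcohol at low temperature while the vinyl triflate and the alkenes are inert.

Step 9
Reactants: 11 the hydroxy vinyl triflate
Product: 12 methyl (2E)-2-[(3Z,7E)-4,8-dimethyldeca-3,7,9-trien-1-yl]-4-hydroxybut-2-enoate
Conditions: Pd(OAc)2 (5 mol %), PPh3 (10 mol %), CO (1 atm), Et3N, MeOH–DMF, rt to 40 °C
Reagents that add atoms: carbon monoxide, [C-]#[O+]; methanol, CO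
Why: Palladium-catalysed methoxycarbonylation of the vinyl triflate (oxidative addition, CO insertion, methanolysis) keeps the alkene geometry, and the CH2OH group trans to the acylpalladium centre cannot lactonise.

Step 10
Reactants: 12 the hydroxy enoate
Product: 13 methyl (2E)-4-bromo-2-[(3Z,7E)-4,8-dimethyldeca-3,7,9-trien-1-yl]but-2-enoate (west fragment)
Conditions: CBr4, PPh3, CH2Cl2, 0 °C
Reagents that add atoms: carbon tetrabromide, BrC(Br)(Br)Br
Why: Appel bromination of the primary γ-hydroxy enoate proceeds by SN2 without allylic transposition and without base.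

Step 11
Reactants: 14 5-bromo-2-methylpent-2-ene; 15 propargyl alcohol
Product: 18 (2Z)-2-(4-methylpent-3-en-1-yl)-3-(tributylstannyl)prop-2-en-1-ol (east fragment), via homoprenylmagnesium bromide 16 (not isolated), via oxamagnesole chelate 17 (not isolated)
Conditions: 14, Mg, Et2O–THF, reflux; 15 (0.4 equiv), CuI (10 mol %), −10 °C to rt; Bu3SnCl, 0 °C to rt; aq. NH4Cl
Reagents that add atoms: tributyltin chloride, CCCC[Sn](Cl)(CCCC)CCCC
Why: Copper-catalysed anti-carbomagnesiation of the propargylic alkoxide puts the homoprenyl group on the inner alkyne carbon and magnesium on the terminal carbon inside a five-membered chelate, so stannylation of the alkenylmagnesium with retention places tin cis to CH2OH.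

Step 12
Reactants: 13 west allylic bromide; 18 east alkenylstannane
Product: 19 methyl (2E,5Z)-2-[(3Z,7E)-4,8-dimethyldeca-3,7,9-trien-1-yl]-6-(hydroxymethyl)-10-methylundeca-2,5,9-trienoate
Conditions: Pd2(dba)3 (2.5 mol %), AsPh3 (20 mol %), THF, rt to 45 °C
Reagents that add atoms: none
Why: The Stille allyl–alkenyl coupling with zerovalent palladium joins the alkenyl group with retention to the unsubstituted terminus C1 of the η3-allyl intermediate under neutral conditions, which keeps the enoate conjugated and gives the skipped 1,4-diene.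

Step 13
Reactants: 19 the seco alcohol
Product: 20 methyl (2E,5Z)-6-(chloromethyl)-2-[(3Z,7E)-4,8-dimethyldeca-3,7,9-trien-1-yl]-10-methylundeca-2,5,9-trienoate
Conditions: PPh3, Cl3CC(O)CCl3, CH2Cl2, −20 to 0 °C
Reagents that add atoms: hexachloroacetone, ClC(Cl)(Cl)C(=O)C(Cl)(Cl)Cl
Why: Appel-type chlorination with PPh3 and hexachloroacetone converts primary allylic alcohols into the unrearranged chlorides with retention of alkene geometry under essentially neutral conditions.

Step 14
Reactants: 20 the seco (Z)-allylic chloride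
Product: 23 target, methyl (1E,4R,7E,11Z)-7,11-dimethyl-4-(6-methylhepta-1,5-dien-2-yl)cyclotetradeca-1,7,11-triene-1-carboxylate, via B-alkyl-9-BBN 21 (not isolated), via potassium ethoxyborate 22 (not isolated)
Conditions: 9-BBN-H dimer (0.5 equiv), THF, 0 °C to rt; KOEt (1.05 equiv), −20 °C; syringe-pump addition (20 h) to (CuOTf)2·C6H5CH3 (10 mol %), DTBM-SEGPHOS (22 mol %, the enantiomer that delivers (R)-23), 1,4-dioxane–THF, 25 °C, final concentration about 2 mM
Reagents that add atoms: none
Why: Proposed new method: 9-BBN-H adds anti-Markovnikov to the only monosubstituted alkene (C12=C13 of the diene), KOEt turns borane 21 into borate 22, and boron-to-copper transmetalation gives a primary C13 alkylcopper bearing the chiral bisphosphine; this binds C14=C15 anti to the C–Cl bond, undergoes SN2′ oxidative addition to a γ-σ-allyl species of trivalent copper and reductively eliminates to form C13–C14 while the double bond moves to C15=CH2. The closest known reaction type is the intermolecular copper-catalysed, γ-selective enantioselective allyl–alkyl coupling of alkyl-9-BBN reagents with (Z)-configured primary allylic chlorides, supported by the copper-catalysed asymmetric SN2′ alkylation of 2-substituted allylic chlorides; the new elements are the intramolecular, macrocyclising use and the 2-alkyl substituent on the allyl chloride. The 14-membered carbocycle closes in a 14-exo SN2′ mode (C15 and its CH2 stay outside the ring), and the competing α-attack to a 16-membered ring is disfavoured by the γ-preference of phosphine-ligated alkylcopper. The single stereocentre C14 is set by the ligand, which distinguishes the enantiotopic faces of the geometrically pure (Z)-C14=C15 alkene, there being no other stereocentre to match or mismatch. Ring closure over oligomerisation is secured by slow addition of preformed 22 to the catalyst and by the two chain-cis alkenes C2=C3 and C6=C7, which fold the chain. Preforming the borate keeps free alkoxide away from the doubly allylic C1–H bonds, exactly one equivalent of B–H spares the new C15=CH2, and neutral alkylcopper should ignore the trisubstituted enoate.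

**Compound list**

1 | neryl acetate | CC(C)=CCC/C(C)=C\COC(C)=O | starting material
2 | (2Z,6E)-8-hydroxy-3,7-dimethylocta-2,6-dien-1-yl acetate | OC/C(C)=C/CC/C(C)=C\COC(C)=O | intermediate
3 | (2Z,6E)-3,7-dimethyl-8-oxoocta-2,6-dien-1-yl acetate | O=C/C(C)=C/CC/C(C)=C\COC(C)=O | intermediate
4 | (2Z,6E)-3,7-dimethylnona-2,6,8-trien-1-yl acetate | C=C/C(C)=C/CC/C(C)=C\COC(C)=O | intermediate
5 | (2Z,6E)-3,7-dimethylnona-2,6,8-trien-1-ol | C=C/C(C)=C/CC/C(C)=C\CO | intermediate
6 | (3E,7Z)-9-bromo-3,7-dimethylnona-1,3,7-triene | C=C/C(C)=C/CC/C(C)=C\CBr | intermediate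
7 | methyl acetoacetate | CC(=O)CC(=O)OC | starting material
8 | sodium lithium dianion of methyl acetoacetate | C=C([O-])C=C([O-])OC.[Na+].[Li+] | intermediate
9 | methyl (6Z,10E)-7,11-dimethyl-3-oxotrideca-6,10,12-trienoate | C=C/C(C)=C/CC/C(C)=C\CCC(=O)CC(=O)OC | intermediate
10 | methyl (2E,6Z,10E)-7,11-dimethyl-3-(triflyloxy)trideca-2,6,10,12-tetraenoate | C=C/C(C)=C/CC/C(C)=C\CC/C(OS(=O)(=O)C(F)(F)F)=C\C(=O)OC | intermediate
11 | (2E,6Z,10E)-1-hydroxy-7,11-dimethyltrideca-2,6,10,12-tetraen-3-yl triflate | C=C/C(C)=C/CC/C(C)=C\CC/C(OS(=O)(=O)C(F)(F)F)=C\CO | intermediate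
12 | methyl (2E)-2-[(3Z,7E)-4,8-dimethyldeca-3,7,9-trien-1-yl]-4-hydroxybut-2-enoate | C=C/C(C)=C/CC/C(C)=C\CC/C(C(=O)OC)=C\CO | intermediate
13 | methyl (2E)-4-bromo-2-[(3Z,7E)-4,8-dimethyldeca-3,7,9-trien-1-yl]but-2-enoate | C=C/C(C)=C/CC/C(C)=C\CC/C(C(=O)OC)=C\CBr | intermediate
14 | 5-bromo-2-methylpent-2-ene | CC(C)=CCCBr | starting material
15 | propargyl alcohol | C#CCO | starting material
16 | (4-methylpent-3-en-1-yl)magnesium bromide | CC(C)=CCC[Mg]Br | intermediate
17 | 4-(4-methylpent-3-en-1-yl)-2,5-dihydro-1,2-oxamagnesole | CC(C)=CCCC1=C[Mg]OC1 | intermediate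
18 | (2Z)-2-(4-methylpent-3-en-1-yl)-3-(tributylstannyl)prop-2-en-1-ol | CCCC[Sn](CCCC)(CCCC)/C=C(\CO)CCC=C(C)C | intermediate
19 | methyl (2E,5Z)-2-[(3Z,7E)-4,8-dimethyldeca-3,7,9-trien-1-yl]-6-(hydroxymethyl)-10-methylundeca-2,5,9-trienoate | C=C/C(C)=C/CC/C(C)=C\CC/C(C(=O)OC)=C\C/C=C(\CO)CCC=C(C)C | intermediate
20 | methyl (2E,5Z)-6-(chloromethyl)-2-[(3Z,7E)-4,8-dimethyldeca-3,7,9-trien-1-yl]-10-methylundeca-2,5,9-trienoate | C=C/C(C)=C/CC/C(C)=C\CC/C(C(=O)OC)=C\C/C=C(\CCl)CCC=C(C)C | intermediate
21 | methyl (2E,5Z)-2-[(3Z,7E)-10-(9-borabicyclo[3.3.1]nonan-9-yl)-4,8-dimethyldeca-3,7-dien-1-yl]-6-(chloromethyl)-10-methylundeca-2,5,9-trienoate | C1CC2CCCC(C1)B2CC/C(C)=C/CC/C(C)=C\CC/C(C(=O)OC)=C\C/C=C(\CCl)CCC=C(C)C | intermediate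
22 | potassium B-ethoxy ate complex of 21 | CCO[B-]1(CC/C(C)=C/CC/C(C)=C\CC/C(C(=O)OC)=C\C/C=C(\CCl)CCC=C(C)C)C2CCCC1CCC2.[K+] | intermediate
23 | methyl (1E,4R,7E,11Z)-7,11-dimethyl-4-(6-methylhepta-1,5-dien-2-yl)cyclotetradeca-1,7,11-triene-1-carboxylate | C=C(CCC=C(C)C)[C@H]1C/C=C(/C(=O)OC)CC/C=C(/C)CC/C=C(\C)CC1 | target

**Count**

Total steps: 14. Longest linear sequence: 13 (steps 1–10, 12, 13, 14).

**Steps most likely to fail**

Step 14. Capture of the tethered alkylcopper may be slower than oligomerisation or loss of the C–B/C–Cu bond. The 2-alkyl substituent may lower reactivity or facial selectivity. Traces of free alkoxide may move the skipped diene into conjugation or cause 1,4-elimination of HCl.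

The fallback makes the same bond with known chemistry. It sets out from 20 and comes back at 23.
- Borane 21, formed as in the route, is oxidised with NaBO3·4H2O to the seco hydroxy chloride F1.
- Buffered Dess–Martin periodinane gives the seco aldehyde chloride F2.
- An intramolecular Nozaki–Hiyama–Kishi allylation closes the ring (CrCl2, NaI, chiral oxazoline–sulfonamide ligand, THF, high dilution). This is the ring closure established for 14-membered cembranoid carbocycles.
- The allylchromium attacks through its γ-carbon C14 in a Zimmerman–Traxler chair, so C15=CH2 again appears and the anti macrocyclic homoallylic alcohol F3 should result. The ligand on divalent chromium governs the absolute sense.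
- Thiocarbonyldiimidazole gives the imidazolylthiocarbonate F4.
- Barton–McCombie deoxygenation (Bu3SnH in high concentration, AIBN, toluene, 80 °C) removes the auxiliary C13 oxygen to reach 23.

Step 12. Transmetalation of the hindered β,β-disubstituted alkenylstannane may be sluggish. Protodestannylation may compete, and prolonged warming may allow migration of the skipped diene into conjugation or erosion of the C2=C3 geometry through η3–η1–η3 interconversion.

The fallback gives up tin and the free hydroxyl. It also removes the reliance on the stannylation in step 11. It sets out from 17 (and 13) and comes back at 19.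
- Chelate 17 is quenched with I2 to the (Z)-iodo allylic alcohol F5.
- Silylation (TBSCl, imidazole) gives the silyl ether F6.
- F6 is converted by t-BuLi and then ZnBr2 into the alkenylzinc, which is joined to 13 by Negishi alkenyl–allyl coupling (Pd(PPh3)4, THF, 0 °C) to give the silylated seco ester F7.
- HF·pyridine, which is not basic, releases 19.

Step 1. The allylic oxidation may stop at partial conversion, over-oxidise, or attack other allylic positions, which would starve the longest sequence at its start.

The fallback replaces C–H oxidation by cleavage and rebuilding. It sets out from 1 and comes back at 3.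
- mCPBA epoxidises the more electron-rich terminal alkene to the racemic 6,7-epoxide F8.
- H5IO6 cleaves F8 to the truncated aldehyde F9.
- The stabilised ylide 2-(triphenylphosphoranylidene)propanal (toluene, 80 °C) rebuilds the (E)-enal 3 by an E-selective Wittig reaction.

**Further compounds**

F1 | step 14 | methyl (2E,5Z)-6-(chloromethyl)-2-[(3Z,7E)-10-hydroxy-4,8-dimethyldeca-3,7-dien-1-yl]-10-methylundeca-2,5,9-trienoate | OCC/C(C)=C/CC/C(C)=C\CC/C(C(=O)OC)=C\C/C=C(\CCl)CCC=C(C)C
F2 | step 14 | methyl (2E,5Z)-6-(chloromethyl)-2-[(3Z,7E)-4,8-dimethyl-10-oxodeca-3,7-dien-1-yl]-10-methylundeca-2,5,9-trienoate | O=CC/C(C)=C/CC/C(C)=C\CC/C(C(=O)OC)=C\C/C=C(\CCl)CCC=C(C)C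
F3 | step 14 | methyl (1E,4R,5S,7E,11Z)-5-hydroxy-7,11-dimethyl-4-(6-methylhepta-1,5-dien-2-yl)cyclotetradeca-1,7,11-triene-1-carboxylate | C=C(CCC=C(C)C)[C@H]1C/C=C(/C(=O)OC)CC/C=C(/C)CC/C=C(\C)C[C@@H]1O
F4 | step 14 | O-(imidazol-1-ylthiocarbonyl) derivative of F3 | C=C(CCC=C(C)C)[C@H]1C/C=C(/C(=O)OC)CC/C=C(/C)CC/C=C(\C)C[C@@H]1OC(=S)n1ccnc1
F5 | step 12 | (2Z)-3-iodo-2-(4-methylpent-3-en-1-yl)prop-2-en-1-ol | I/C=C(\CO)CCC=C(C)C
F6 | step 12 | tert-butyl{[(2Z)-3-iodo-2-(4-methylpent-3-en-1-yl)prop-2-en-1-yl]oxy}dimethylsilane | I/C=C(\CO[Si](C)(C)C(C)(C)C)CCC=C(C)C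
F7 | step 12 | tert-butyldimethylsilyl ether of 19 | C=C/C(C)=C/CC/C(C)=C\CC/C(C(=O)OC)=C\C/C=C(\CO[Si](C)(C)C(C)(C)C)CCC=C(C)C
F8 | step 1 | (2Z)-5-(3,3-dimethyloxiran-2-yl)-3-methylpent-2-en-1-yl acetate (racemic) | CC1(C)OC1CC/C(C)=C\COC(C)=O
F9 | step 1 | (2Z)-3-methyl-6-oxohex-2-en-1-yl acetate | O=CCC/C(C)=C\COC(C)=O
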